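The coupling partner is the limiting reagent of this flask: each product costs it twice, in step 2 and again in step 3, so its charge allows 47.5% product.

substrate 0.050 M (fed, over 30 s); coupling partner 0.950 equiv; time 3.0 min

    substrate ⇌ intermediate A (K1 = 1.5, k1 = 0.044 /s)
    coupling partner + intermediate A → intermediate B (k2 = 0.48 /M/s)
    coupling partner + intermediate B → intermediate C (k3 = 1.1 /M/s)
    intermediate C → product (k4 = 0.11 /s)

- the reaction counts as stopped when no species that holds the substrate changes by six tenths of a point or more over the second half of the time
- run time (flask): 3.0 min

1. the state of affairs at 3.0 min: stopped, and by what, or still going (it is still moving / forward and back rates have come level / the coupling partner has run out first / all of the substrate has reacted)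
2. part of the substrate gone at 3.0 min
3. the product standing at 3.0 min, as a percentage of the substrate charged

The ledger below is my own, in fractions of the substrate charged. Step 1 relaxes in 0.158 min, short against the 3.0 min, so substrate and intermediate A count as one pool with 60.0% in intermediate A. Intermediate C, with a half-life of 0.11 min, is entered with product.

Steps 2 and 3 draw on the same coupling partner, so their rates compare without it. Step 3 starts with nothing to act on, but as intermediate B builds, the comparison drifts towards equality, reached at the level ratio 0.436, the intermediate B per intermediate A at which both steps draw alike. Intermediate B is then 26.2% of the pool.

Two balances close the books: pool, intermediate B and product sum to the charge, and intermediate B plus twice the product equals the partner spent. Fully spent, this leaves a pool of 46.4%. At level, the partner falls at twice step 2's rate, 0.802 /min with the closing intermediate A. Counted from mid-feed, 2.75 min, that leaves 11.0% of its own charge.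

| Entry | At the asked time | Books closed |
|---|---|---|
| Intermediate B | 13.4% | 12.2% |
| Product with intermediate C | 35.6% | 41.4% |
| Substrate | 20.4% | 18.6% |

So 79.6% of the substrate is gone and, with 5.8 percentage points of product still to come, the flask is reckoned as still moving.

The forecast gives it is still moving, 81% and 36%, holding that “a little remains and product is still creeping up”. The simulation gives it is still moving, 79.7% gone and 35.6% product, with the coupling partner at 8.82% against the reckoned 11.0%.

At 3.00 min the flask holds 0.481 intermediate B per intermediate A against the level ratio 0.436, and step 2 draws 0.91 of step 3's rate. The neighbouring flask, read at 12 min, tests the closed books, its coupling partner standing at 0%. The ledger entered 12.2% intermediate B, 41.4% product and 18.6% substrate. That flask holds 13.6% intermediate B, 0.497 per intermediate A, and 40.7% product, so intermediate B plus twice the product falls 0.0046 points short of the partner charged, a gap that counts unspent coupling partner and twice the intermediate C; its substrate stands at 18.3%.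

The constants used here belong to no real substance; the rest is arithmetic.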